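## Retrosynthetic overview

1. (+)-Lariciresinol (**10**) comes from the C2-symmetric (8R,8'R)-secoisolariciresinol (**9**). Oxidation at one benzylic C7–H gives a p-quinone methide, which the 9'-OH traps 5-exo. This closes the only ring, makes the two halves inequivalent, and temporarily dearomatises one guaiacyl ring.
2. **9** comes from the bis-O-benzyl diol **8** by hydrogenolysis. **8** comes from the C2-symmetric bis-imide **7** by reductive removal of the auxiliary.
3. **7** comes from oxidative homocoupling of two molecules of the Evans imide **6** (C8–C8' bond). This sets both C8 and C8' (R,R).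
4. **6** is made from benzyl-protected dihydroferulic acid **4** and (S)-4-benzyloxazolidin-2-one (**5**). **4** is made from ferulic acid (**1**).

Assumptions (one line each):
- Ferulic acid is the (E)-isomer.
- The (S)-auxiliary gives the (R,R)-dimer. In each coupling the partner carbon approaches the Z-enolate face anti to the auxiliary benzyl group, as in Evans alkylation. With CIP priorities C(=O)N > C8/C8' > CH2Ar > H, this gives R at both carbons.

## Route

**Step 1**
Reactants: **1** (E)-ferulic acid
Product: **2** 3-(4-hydroxy-3-methoxyphenyl)propanoic acid (dihydroferulic acid)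
Conditions: H2 (1 atm), 10% Pd/C, EtOH, rt
Reagents that add atoms: none
Why: Catalytic hydrogenation reduces the conjugated C=C chemoselectively and leaves the arene and the free acid untouched. No stereocenter is formed.

**Step 2**
Reactants: **2** dihydroferulic acid; **3** benzyl bromide
Product: **4** 3-(4-benzyloxy-3-methoxyphenyl)propanoic acid
Conditions: one pot. BnBr (2.3 equiv), K2CO3, DMF, 60 °C; then 2 M NaOH(aq)/MeOH, 50 °C; acidify to pH 2.
Reagents that add atoms: benzyl bromide, BrCc1ccccc1 (the benzyl group ends up on the phenol oxygen)
Why: Williamson O-benzylation alkylates both the phenol and the carboxylate, and saponification then frees the acid. The aryl benzyl ether is base-stable, so the phenol is masked through the enolate chemistry.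

**Step 3**
Reactants: **4** 3-(4-benzyloxy-3-methoxyphenyl)propanoic acid; **5** (S)-4-benzyloxazolidin-2-one
Product: **6** (S)-4-benzyl-3-[3-(4-benzyloxy-3-methoxyphenyl)propanoyl]oxazolidin-2-one
Conditions: PivCl, Et3N, THF, 0 °C; then **5**, LiCl, rt
Reagents that add atoms: none (the pivaloyl group is lost as pivalic acid)
Why: Acylation through the mixed pivalic anhydride installs the Evans auxiliary by N-acylation. No stereocenter is formed.

**Step 4**
Reactants: **6** (S)-4-benzyl-3-[3-(4-benzyloxy-3-methoxyphenyl)propanoyl]oxazolidin-2-one, 2 equiv (two molecules of **6** are joined: 2 × **6** → **7** + 2 H)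
Product: **7** (2R,3R)-2,3-bis(4-benzyloxy-3-methoxybenzyl)succinoyl bis[(S)-4-benzyloxazolidin-2-one]
Conditions: NaHMDS (1.1 equiv per **6**), THF, −78 °C, 1 h; then Fe(acac)3 (1.2 equiv per **6**), −78 °C to 0 °C
Reagents that add atoms: none (NaHMDS and Fe(acac)3 only remove two H as the enolates are oxidised; no atoms of either reagent remain in **7**)
Why: This is an oxidative enolate homocoupling. The chelated Z-sodium enolate is oxidised by Fe(III) to a radical or enolate pair, and the auxiliary benzyl group shields one face, so C–C bond formation between the two α-carbons gives the C2-symmetric (R,R) dimer, setting C8 and C8' together. The meso-type (R,S) dimer is a minor product and is removed by chromatography.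

**Step 5**
Reactants: **7** (2R,3R)-bis-imide
Product: **8** (2R,3R)-2,3-bis(4-benzyloxy-3-methoxybenzyl)butane-1,4-diol
Conditions: LiBH4 (4 equiv), MeOH (4 equiv), THF, 0 °C to rt
Reagents that add atoms: none (only hydride is delivered; auxiliary **5** is recovered)
Why: Exocyclic C=O cleavage of the N-acyl oxazolidinone by borohydride (Evans auxiliary removal) gives the primary alcohols. C8 and C8' are not epimerised under these mild conditions, and the benzyl ethers are inert to borohydride.

**Step 6**
Reactants: **8** bis-O-benzyl diol
Product: **9** (−)-secoisolariciresinol, (2R,3R)-2,3-bis(4-hydroxy-3-methoxybenzyl)butane-1,4-diol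
Conditions: H2 (1 atm), 10% Pd/C, EtOAc/EtOH, rt, 3 h
Reagents that add atoms: none
Why: Hydrogenolysis of the aryl benzyl ethers frees both guaiacol OH groups. The stereocenters are untouched, and the primary alcohols are not benzylic, so they are not cleaved.

**Step 7**
Reactants: **9** (−)-secoisolariciresinol
Product: **10** (+)-lariciresinol
Conditions: DDQ (0.6 equiv), anhydrous 1,4-dioxane, 4 Å MS, solid NaHCO3, 0 °C to rt, 2 h; chromatograph and recycle recovered **9**
Reagents that add atoms: none (DDQ only removes H2 as DDQH2)
Why: Proposed new method: DDQ abstracts hydride from one benzylic C7–H of the electron-rich 4-alkylguaiacol, giving a p-quinone methide that dearomatises one ring. The 9'-OH adds to C7 in a 5-exo closure with rearomatisation, forming the tetrahydrofuran (O–C9'–C8'–C8–C7). The closest known reactions are DDQ dehydrogenation of 4-alkylphenols to p-quinone methides and intramolecular oxa-Michael addition to them. Because **9** is C2-symmetric, either half gives the same product, so the symmetry is broken without any selectivity problem between halves. C8 and C8' are unchanged, and the (R,R) backbone fixes the cis relationship of C9 (CH2OH) and C7' (CH2Ar) on the new ring. The new C7 centre is expected trans to C9 (the target's 2,3-trans arrangement), because the aryl group of the quinone methide prefers the face away from the C8 CH2OH in the cyclisation transition state; this selectivity is the main uncertainty. Solid NaHCO3 suppresses acid-driven Friedel–Crafts closure to the aryltetralin, and limiting DDQ to 0.6 equiv minimises a second cyclisation to the furofuran (pinoresinol-type).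

## Final checks

- The product of Step 7 has a THF ring of O, C9', C8', C8 and C7, with Ar on C7, CH2OH on C8 and CH2Ar on C8'. This matches the target SMILES.
- In the target SMILES, CH2OH (C8) and CH2Ar (C8') are cis on the ring, and the C7 aryl is trans to CH2OH. CIP analysis gives C7 = S, C8 = R, C8' = R, so (2S,3R,4R) in ring numbering. The C8 and C8' descriptors match those of **9** (R,R), which is what Step 7 requires.
- The SMILES of **7**, **8** and **9** all encode (R,R). The auxiliary in **5** and **6** is (S).
- Step 4 joins two molecules of **6** and loses two H, so the atoms balance (2 × C27H27NO6 → C54H52N2O12 for **7**, with the oxidant leaving no atoms).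
- The only protecting group (Bn) is removed before the final step. Every stereocenter is set once, in Step 4 (C8, C8') or Step 7 (C7), and nothing downstream epimerises them.

## Compound list

1 | (E)-ferulic acid | COc1cc(/C=C/C(=O)O)ccc1O | starting material
2 | dihydroferulic acid | COc1cc(CCC(=O)O)ccc1O | intermediate
3 | benzyl bromide | BrCc1ccccc1 | starting material
4 | 3-(4-benzyloxy-3-methoxyphenyl)propanoic acid | COc1cc(CCC(=O)O)ccc1OCc1ccccc1 | intermediate
5 | (S)-4-benzyloxazolidin-2-one | O=C1N[C@@H](Cc2ccccc2)CO1 | starting material
6 | (S)-4-benzyl-3-[3-(4-benzyloxy-3-methoxyphenyl)propanoyl]oxazolidin-2-one | COc1cc(CCC(=O)N2[C@@H](Cc3ccccc3)COC2=O)ccc1OCc1ccccc1 | intermediate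
7 | (2R,3R)-bis-imide dimer | O=C(N1[C@@H](Cc2ccccc2)COC1=O)[C@H](Cc1ccc(OCc2ccccc2)c(OC)c1)[C@@H](Cc1ccc(OCc2ccccc2)c(OC)c1)C(=O)N1[C@@H](Cc2ccccc2)COC1=O | intermediate
8 | (2R,3R)-2,3-bis(4-benzyloxy-3-methoxybenzyl)butane-1,4-diol | OC[C@H](Cc1ccc(OCc2ccccc2)c(OC)c1)[C@@H](Cc1ccc(OCc2ccccc2)c(OC)c1)CO | intermediate
9 | (−)-secoisolariciresinol | OC[C@H](Cc1ccc(O)c(OC)c1)[C@@H](Cc1ccc(O)c(OC)c1)CO | intermediate
10 | (+)-lariciresinol | COc1cc(C[C@H]2CO[C@H](c3ccc(O)c(OC)c3)[C@H]2CO)ccc1O | target

## Totals

Total steps: 7. Longest linear sequence: 7 (1 → 2 → 4 → 6 → 7 → 8 → 9 → 10).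

## Three steps most likely to fail

1. **Step 7 (oxidative desymmetrising cyclisation).** Risks are over-oxidation to the furofuran, phenol dehydrodimerisation, aryltetralin formation, and a modest C7 diastereomeric ratio.
   - Fallback (different approach): build C7 by aldol. Add the lithium enolate of (R)-β-(4-benzyloxy-3-methoxybenzyl)-γ-butyrolactone to O-benzylvanillin, and reduce the adduct with LiAlH4 to the triol. Close the THF by Mitsunobu-type cyclodehydration, in which the C9' primary alcohol is activated and the C7 hydroxyl closes the five-membered ring (activation of C9 would only give an oxetane and does not compete). Finish by hydrogenolysis of the benzyl groups.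
2. **Step 4 (Fe(III) oxidative homocoupling).** Yield, dimer-versus-meso ratio, or the facial sense could be poor.
   - Fallback (different approach): double Stobbe-type condensation of O-benzylvanillin with dimethyl succinate to the bis-benzylidene succinate. Then asymmetric Rh- or Ru-bisphosphine hydrogenation to the (R,R)-dibenzylsuccinate, and LiAlH4 reduction to **8**.
3. **Step 5 (auxiliary removal).** Endocyclic attack could give hydroxy-amide byproducts and stall the reduction.
   - Fallback (different approach): hydrolyse **7** with LiOOH to the (R,R)-dibenzylsuccinic acid, then reduce with BH3·THF to **8**.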